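**Compound numbers used throughout:** 1 nerol; 2 neryl TBS ether; 3 terminal (E)-allylic alcohol; 4 allylic bromide; 5 geranyl bromide; 6 geranyl phenyl sulfone; 7 lithiated 6; 8 C20 sulfone; 9 C20 silyl ether; 10 (2Z,6E,10E)-geranylgeraniol; 11 its acetate; 12 bicyclic dienol; 13 its triethylsilyl ether; 14 bis-epoxide; 15 bis-allylic diol; 16 diacetate silyl ether; 17 target.

**Numbering of atoms:** the ring is numbered as an azulene (C1 carries the chain, C3a the angular methyl, C5 the ring acetoxy group, C6 the methylidene, C8a the ring-fusion hydrogen). The chain is C1' (carbinol) to C5' (isopropenyl carbon), with C4' the acetoxy carbon. Chain carbons C1–C16 of the open-chain compounds map as C1→C4, C2→C5, C3→C6, C4→C7, C5→C8, C6→C8a, C7→C3a, C8→C3, C9→C2, C10→C1, C11→C1', C12→C2', C13→C3', C14→C4', C15→C5'.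

## Analysis of the target

Compound 17 is a diterpenoid diacetate on a trans-fused hydroazulene: a cyclopentane (C1, C2, C3, C3a, C8a) fused to a cycloheptane (C3a, C4–C8, C8a), with an eight-carbon chain on C1. It has six stereocentres: C1 (S), C3a (R), C5 (S), C8a (S), C1' (S) and C4' (S). The angular methyl on C3a and H-8a are trans; the chain on C1 is cis to the angular methyl and to C8, which is the more crowded arrangement on the five-membered ring. The C5 acetoxy group lies on the face opposite to the angular methyl, C1' is a tertiary carbinol bonded directly to C1, and C4' is a remote secondary centre with no stereochemical relay to the ring. The sensitive groups are two secondary allylic acetates, each beside a 1,1-disubstituted alkene (ionisation, allylic shift, alkene migration under acid), and a tertiary alcohol that dehydrates easily and sits 1,4 to the C4' oxygen. The hard part is the contiguous array C3a (quaternary)–C8a–C1–C1' together with the seven-membered ring. The strategy rests on one feature: the atoms C4–C5–C6–C7–C8–C8a–C3a–C3–C2–C1–C1'–C2'–C3'–C4'–C5', with methyl-derived branches on C6, C3a, C1' and C5', form an unbroken head-to-tail tetraprenyl chain. Only C3a–C4 and C1–C8a are additional C–C bonds, C1' bears the hydroxyl where a cyclisation cation would be hydrated, and the C5 and C4' oxygens each sit next to a methyl-derived methylene, the trace of an allylic oxidation with alkene shift.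

## Retrosynthetic reasoning

**17 ⇒ 16 ⇒ 15.** The last operations are at heteroatom level: the O–Si bond on C1' and the two ester C–O bonds. The tertiary hydroxyl is kept silylated to the end so that only the two secondary allylic alcohols of 15 are acylated and the final unmasking of 16 needs nothing stronger than buffered fluoride.

**15 ⇒ 14.** Each allylic alcohol with its neighbouring methylidene is traced back to a trisubstituted epoxide. The C5–O and C4'–O bonds already exist in 14, so both carbinol configurations are decided at the epoxide stage. The forward step only has to remove a proton from the methyl group on C6 and on C5' in a syn elimination, and not from C7 or C3'.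

**14 ⇒ 13 ⇒ 12.** Removing the two epoxide oxygens leaves the two trisubstituted alkenes of 12 (C5=C6 in the ring, C4'=C5' at the chain end). Both new carbinol centres (5S and 4'S) require the same sense of a catalyst-controlled epoxidation, so one catalyst serves both alkenes; at the ring the face wanted is also the one away from the angular methyl. The silyl ether of 13 is introduced first because a free C1' hydroxyl would open the C4',C5' epoxide to a tetrahydrofuran.

**12 ⇒ 11 (key disconnection).** Cutting C3a–C4 and C1–C8a and removing the C1' hydroxyl unravels both rings to the open-chain acetate 11. These are the only two ring bonds that are not part of the tetraprenyl chain; any other cut would require separate construction of the four contiguous stereocentres. The gain is two rings, two C–C bonds and four stereocentres in one step. The 2Z alkene supplies the cis ring alkene, and the 6E and 10E alkenes encode two of the three relative relations. The forward reaction must ionise the allylic acetate, join C4 to C3a (seven-membered ring) while C8a is joined to C1 (five-membered ring), and end by hydration at C1'. It must override the normal closure to a six-membered ring, so this step carries the risk of the route.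

**11 ⇒ 10 ⇒ 9 ⇒ 8 ⇒ 4 + 6 (through 7).** After exchange of acetate for silyl ether (11, 10, 9), the chain is cut at the doubly allylic C8–C9 bond (the future C3–C2 bond). This divides it into two C10 halves that exist with defined geometry: the Z half from 1 and the E half from 5. The bond is made by alkylation of the sulfonyl carbanion 7 with bromide 4, and the sulfonyl group of 8 is then removed reductively. No trisubstituted alkene is created in the sequence; all three are inherited.

**4 ⇒ 3 ⇒ 2 ⇒ 1 and 6 ⇒ 5.** Bromide 4 comes from alcohol 3, and 3 from E-selective allylic oxidation of the terminal methyl group of 2. A silyl ether is used in place of the acetate because the carbanion 7 and the hydride of the desulfonylation would both attack an ester; the acetate is put on only after the chain is complete. Sulfone 6 is one substitution away from 5.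

## Alternatives that were turned down

**Alternative 1:** The cyclopentane is the starting ring and two substituent bonds are disconnected, C3a–CH3 and C8a–C8. In the forward sense enone A1 takes up a methyl group from AlMe3 under a chiral copper catalyst (for example CuTC, copper thiophene-2-carboxylate, with a phosphoramidite). This creates the quaternary C3a, and the aluminium enolate is allylated at C8a anti to the larger C4 arm to give ketone A2, with allyl cis to methyl. In its favour, the hardest single centre, C3a, is set by a known type of catalytic asymmetric reaction, the C1 carbonyl is a handle for the side chain, and every later bond can be made by routine chemistry. On predictability this alternative is stronger than the chosen route. Against it, the enolate must distinguish a methyl group from a CH2R group on the neighbouring quaternary carbon, so the facial bias for C8a is small. No ring is closed, so the seven-membered ring still has to be built. The C1 ketone must become a CH carrying a tertiary carbinol with control at C1 (contra-thermodynamic, cis to C8) and at C1', and C4' remains untouched. This amounts to well over twenty steps. The chosen strategy offers in exchange the whole skeleton and four stereocentres in one operation and fourteen steps in total.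

**Alternative 2:** The five-membered ring is derived from a six-membered one, with C1–C2 formed by a 1,2-shift. Irradiation of diazoketone A3 (a trans-fused six–seven bicycle from a Robinson annulation) expels N2, C2 migrates from the carbonyl carbon to the carbene carbon C1, and methanol adds to the ketene to give ester A4. The Wolff contraction is dependable, the annulation chemistry is classical and the trans fusion can be set by a dissolving-metal reduction; on robustness of the individual steps it is at least as strong as the chosen route. Against it, the key step rearranges the skeleton but adds no carbon. The ketone of the precursor is flanked by two methylene groups, and diazo transfer must occur at the more hindered one (C1). C1 is set only by protonation of a ketene-derived enol and stays epimerisable beside the ester. The ester must still be homologated to the eight-carbon chain with control at C1'. The C5 ketal must be turned into the C5 acetoxy/C6 methylidene pair with regiocontrol, and C4' has to be oxidised. The sequence is long and linear, whereas the chosen strategy takes every skeletal carbon from two C10 alcohols and needs no ring-size adjustment.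

**Alternative 3:** The last C–C bond disconnected is C5–C6. The seco compound A5 carries the C5 aldehyde on the C3a arm and a 2-bromoalkene at C6. CrCl2 (divalent chromium) with catalytic NiCl2 converts the bromide into an alkenyl species of trivalent chromium, which adds to the aldehyde and closes the seven-membered ring to alcohol A6; one acetylation would give 17. This closure produces exactly the 2-methylidenecycloheptanol motif, tolerates acetate and free tertiary hydroxyl, and needs no later oxidation of the ring. On that point it is stronger than the chosen route, which needs epoxidation and isomerisation. Against it, the C5 configuration depends on substrate control in a medium-ring closure. More seriously, A5 already contains C1, C3a, C8a, C1' and C4', so the difficult array must be assembled beforehand by a long sequence of the kind described under alternative 1. The key step does not address the main problem of the target. The chosen strategy places the key step on that array and accepts a step that is not yet known chemistry.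

Key step: step 9

**Remarks (assumptions).** Commercial 5 is taken as the pure (2E) isomer. The acid of step 9 is a confined chiral imidodiphosphorimidate, (ArO)2P(=NSO2CF3)–NH–P(=NSO2CF3)(OAr)2, with two 3,3'-diaryl-1,1'-bi-2-naphthol units. Its sense of induction cannot be derived from a model, so the enantiomer that leads to 12 is meant.

## Route

Step 1
Reactants: 1 nerol, (2Z)-3,7-dimethylocta-2,6-dien-1-ol
Product: 2 tert-butyl{[(2Z)-3,7-dimethylocta-2,6-dien-1-yl]oxy}dimethylsilane
Conditions: TBSCl, imidazole, CH2Cl2, 0 °C to rt
Reagents that add atoms: tert-butyldimethylsilyl chloride, CC(C)(C)[Si](C)(C)Cl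
Why: Standard silylation of a primary allylic alcohol; unlike an ester, the silyl ether tolerates the carbanion of step 5 and the hydride of step 6.

Step 2
Reactants: 2 tert-butyl{[(2Z)-3,7-dimethylocta-2,6-dien-1-yl]oxy}dimethylsilane
Product: 3 (2E,6Z)-8-{[tert-butyl(dimethyl)silyl]oxy}-2,6-dimethylocta-2,6-dien-1-ol
Conditions: SeO2 (0.3 equiv), t-BuOOH (3 equiv), salicylic acid (0.1 equiv), CH2Cl2, rt
Reagents that add atoms: selenium dioxide, O=[Se]=O (transfers the oxygen atom); tert-butyl hydroperoxide, CC(C)(C)OO (stoichiometric oxygen source that re-oxidises selenium)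
Why: Catalytic SeO2 allylic oxidation (ene reaction, then [2,3]-sigmatropic shift) attacks the electron-richer terminal alkene, the C2=C3 alkene being deactivated by its allylic oxygen; it oxidises the methyl group trans to the chain and so should give the E allylic alcohol without touching the 2Z alkene.

Step 3
Reactants: 3 (2E,6Z)-8-{[tert-butyl(dimethyl)silyl]oxy}-2,6-dimethylocta-2,6-dien-1-ol
Product: 4 {[(2Z,6E)-8-bromo-3,7-dimethylocta-2,6-dien-1-yl]oxy}(tert-butyl)dimethylsilane
Conditions: CBr4, PPh3, CH2Cl2, 0 °C
Reagents that add atoms: carbon tetrabromide, BrC(Br)(Br)Br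
Why: Appel reaction; the primary allylic alcohol is converted by SN2 under neutral conditions, so neither allylic shift nor loss of alkene geometry is expected.

Step 4
Reactants: 5 geranyl bromide, (2E)-1-bromo-3,7-dimethylocta-2,6-diene
Product: 6 geranyl phenyl sulfone, {[(2E)-3,7-dimethylocta-2,6-dien-1-yl]sulfonyl}benzene
Conditions: PhSO2Na, DMF, rt
Reagents that add atoms: sodium benzenesulfinate, [Na+].[O-]S(=O)c1ccccc1
Why: S-alkylation of the sulfinate at the primary allylic carbon (SN2); the E alkene is retained.

Step 5
Reactants: 6 geranyl phenyl sulfone; 4 {[(2Z,6E)-8-bromo-3,7-dimethylocta-2,6-dien-1-yl]oxy}(tert-butyl)dimethylsilane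
Product: 8 tert-butyl{[(2Z,6E,10E)-9-(benzenesulfonyl)-3,7,11,15-tetramethylhexadeca-2,6,10,14-tetraen-1-yl]oxy}dimethylsilane (racemic at C9), via lithiated geranyl phenyl sulfone 7 (not isolated)
Conditions: n-BuLi, THF, −78 °C; then 4, −78 to −20 °C
Reagents that add atoms: none
Why: α-Alkylation of a sulfonyl-stabilised allyl anion with a primary allylic bromide (sulfone-based prenyl chain extension) forms the C8–C9 bond by SN2, so all three trisubstituted alkenes keep their geometry; the racemic C9 centre disappears in step 6.

Step 6
Reactants: 8 tert-butyl{[(2Z,6E,10E)-9-(benzenesulfonyl)-3,7,11,15-tetramethylhexadeca-2,6,10,14-tetraen-1-yl]oxy}dimethylsilane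
Product: 9 tert-butyldimethyl{[(2Z,6E,10E)-3,7,11,15-tetramethylhexadeca-2,6,10,14-tetraen-1-yl]oxy}silane
Conditions: PdCl2(dppp) (5 mol %), LiBHEt3 (2.5 equiv), THF, 0 °C
Reagents that add atoms: none
Why: Palladium-catalysed hydride desulfonylation of an allylic sulfone: zerovalent palladium ionises the C–S bond to a π-allyl complex and hydride goes to the less substituted terminus C9, which should leave the C10=C11 alkene in place and E; the silyl ether is inert.

Step 7
Reactants: 9 tert-butyldimethyl{[(2Z,6E,10E)-3,7,11,15-tetramethylhexadeca-2,6,10,14-tetraen-1-yl]oxy}silane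
Product: 10 (2Z,6E,10E)-3,7,11,15-tetramethylhexadeca-2,6,10,14-tetraen-1-ol
Conditions: TBAF, THF, 0 °C to rt
Reagents that add atoms: none
Why: Fluoride cleavage of the primary silyl ether; no acid is present that could start a cyclisation of the polyene.

Step 8
Reactants: 10 (2Z,6E,10E)-3,7,11,15-tetramethylhexadeca-2,6,10,14-tetraen-1-ol
Product: 11 (2Z,6E,10E)-3,7,11,15-tetramethylhexadeca-2,6,10,14-tetraen-1-yl acetate
Conditions: Ac2O, pyridine, DMAP (cat.), CH2Cl2, 0 °C
Reagents that add atoms: acetic anhydride, CC(=O)OC(C)=O
Why: Acylation of a primary allylic alcohol under basic conditions; the ionisable group is installed only after all carbanion and hydride chemistry is finished.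

Step 9
Reactants: 11 (2Z,6E,10E)-3,7,11,15-tetramethylhexadeca-2,6,10,14-tetraen-1-yl acetate
Product: 12 (2S)-2-[(1S,3aR,8aS)-3a,6-dimethyl-1,2,3,3a,4,7,8,8a-octahydroazulen-1-yl]-6-methylhept-5-en-2-ol
Conditions: confined chiral imidodiphosphorimidate acid (5 mol %), H2O (3 equiv), CHCl3/(CF3)3COH, −30 °C
Reagents that add atoms: water, O
Why: Proposed new method: protonation of the acetate by the confined acid and loss of acetic acid should give, from the 2Z alkene, a cisoid C4–C5–C6 allyl cation held as an ion pair in the chiral pocket; its C4 terminus is attacked by C3a of the 6E alkene while C8a is attacked at the same time by C1 of the 10E alkene, so that no free secondary cation at C8a has to exist, and the tertiary C1' cation is hydrated. The closest known reaction type is the Brønsted-acid-catalysed cationic cyclisation of terpenyl acetates inside a hexameric resorcinarene capsule, together with enantioselective polyene cyclisation by confined imidodiphosphorimidate acids; neither has been shown for a bond from C4 to the more substituted alkene carbon C3a. The seven-membered ring closes in the 7-endo mode (both carbons of the C8a=C3a alkene end up in the ring) and the five-membered ring in the 5-exo mode (C1' stays outside). C3a and C8a are related by anti addition across the E-configured C8a=C3a alkene, which gives the trans ring fusion, and C1 and C1' by anti addition of C8a and water across the E-configured C1=C1' alkene. The relation of C8a to C1 follows from the fold of the C3a–C3–C2–C1 tether and the absolute sense from the chiral anion, and both must be imposed by the catalyst pocket. The step needs attack at C3a instead of the Markovnikov attack at C8a (six-membered ring), ionisation of the acetate in preference to protonation of the terminal C4'=C5' alkene, and hydration instead of proton loss; the substrate itself secures only the cis ring alkene (2Z) and the two local anti relations (6E, 10E).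

Step 10
Reactants: 12 (2S)-2-[(1S,3aR,8aS)-3a,6-dimethyl-1,2,3,3a,4,7,8,8a-octahydroazulen-1-yl]-6-methylhept-5-en-2-ol
Product: 13 triethyl({(2S)-2-[(1S,3aR,8aS)-3a,6-dimethyl-1,2,3,3a,4,7,8,8a-octahydroazulen-1-yl]-6-methylhept-5-en-2-yl}oxy)silane
Conditions: TESOTf, 2,6-lutidine, CH2Cl2, −78 to 0 °C
Reagents that add atoms: triethylsilyl trifluoromethanesulfonate, CC[Si](CC)(CC)OS(=O)(=O)C(F)(F)F
Why: A silyl triflate with a hindered base is needed for the tertiary alcohol; the ether prevents the C1' hydroxyl from opening the C4',C5' epoxide to a tetrahydrofuran and from consuming the base of step 12.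

Step 11
Reactants: 13 triethyl({(2S)-2-[(1S,3aR,8aS)-3a,6-dimethyl-1,2,3,3a,4,7,8,8a-octahydroazulen-1-yl]-6-methylhept-5-en-2-yl}oxy)silane
Product: 14 bis-epoxide of 13: (5S,6R)-5,6-epoxide on the face of the seven-membered ring opposite to the C3a methyl group, and (4'S)-4',5'-epoxide (a 3-substituted (3S)-2,2-dimethyloxirane); C1' triethylsilyl ether unchanged
Conditions: 1,2:4,5-di-O-isopropylidene-β-L-erythro-2,3-hexodiulo-2,6-pyranose (ent-Shi ketone, 0.6 equiv), KHSO5 (as Oxone), K2CO3, n-Bu4NHSO4, MeCN/CH2(OMe)2/aq. Na2B4O7 buffer (pH 10.5), 0 °C
Reagents that add atoms: potassium peroxymonosulfate, [K+].[O-]S(=O)(=O)OO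
Why: Shi epoxidation (chiral dioxirane, spiro transition state) of both trisubstituted alkenes; by the usual model the L-fructose-derived ketone should give the S configuration at the CH carbon of each alkene, that is 4'S in the chain and 5S in the ring, where this face is also the one not screened by the C3a methyl group (matched case). C6 follows as R because the epoxide is cis.

Step 12
Reactants: 14 bis-epoxide of 13
Product: 15 (3S,6S)-6-[(1S,3aR,5S,8aS)-5-hydroxy-3a-methyl-6-methylidenedecahydroazulen-1-yl]-2-methyl-6-[(triethylsilyl)oxy]hept-1-en-3-ol
Conditions: Et2AlTMP (6 equiv, from LiTMP and Et2AlCl), toluene, 0 °C; aq. Rochelle salt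
Reagents that add atoms: none
Why: Isomerisation of epoxides to allylic alcohols with a dialkylaluminium amide: aluminium binds the epoxide oxygen and the amide removes, in a syn fashion, a proton from the alkyl group cis to the epoxide hydrogen, which is a methyl group in both epoxides (C6–CH3 in the ring, one C5' methyl in the chain). The C5–O and C4'–O bonds are not broken, so both configurations are retained.

Step 13
Reactants: 15 (3S,6S)-6-[(1S,3aR,5S,8aS)-5-hydroxy-3a-methyl-6-methylidenedecahydroazulen-1-yl]-2-methyl-6-[(triethylsilyl)oxy]hept-1-en-3-ol
Product: 16 (3S,6S)-6-[(1S,3aR,5S,8aS)-5-acetoxy-3a-methyl-6-methylidenedecahydroazulen-1-yl]-2-methyl-6-[(triethylsilyl)oxy]hept-1-en-3-yl acetate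
Conditions: Ac2O, pyridine, DMAP (cat.), CH2Cl2, rt
Reagents that add atoms: acetic anhydride, CC(=O)OC(C)=O
Why: Acylation of the two secondary allylic alcohols with retention at carbon; the tertiary oxygen is silylated and does not react.

Step 14
Reactants: 16 (3S,6S)-6-[(1S,3aR,5S,8aS)-5-acetoxy-3a-methyl-6-methylidenedecahydroazulen-1-yl]-2-methyl-6-[(triethylsilyl)oxy]hept-1-en-3-yl acetate
Product: 17 (3S,6S)-6-[(1S,3aR,5S,8aS)-5-acetoxy-3a-methyl-6-methylidenedecahydroazulen-1-yl]-6-hydroxy-2-methylhept-1-en-3-yl acetate (CNP0151143.1)
Conditions: HF·pyridine, pyridine, THF, 0 °C to rt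
Reagents that add atoms: none
Why: Fluoride-mediated cleavage of the tertiary silyl ether under buffered conditions that should leave the acetates, the allylic systems and the tertiary alcohol intact.

## Compound list

1 | nerol, (2Z)-3,7-dimethylocta-2,6-dien-1-ol | CC(C)=CCC/C(C)=C\CO | starting material
2 | tert-butyl{[(2Z)-3,7-dimethylocta-2,6-dien-1-yl]oxy}dimethylsilane | CC(C)=CCC/C(C)=C\CO[Si](C)(C)C(C)(C)C | intermediate
3 | (2E,6Z)-8-{[tert-butyl(dimethyl)silyl]oxy}-2,6-dimethylocta-2,6-dien-1-ol | CC(C)(C)[Si](C)(C)OC/C=C(C)\CC/C=C(\C)CO | intermediate
4 | {[(2Z,6E)-8-bromo-3,7-dimethylocta-2,6-dien-1-yl]oxy}(tert-butyl)dimethylsilane | CC(C)(C)[Si](C)(C)OC/C=C(C)\CC/C=C(\C)CBr | intermediate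
5 | geranyl bromide, (2E)-1-bromo-3,7-dimethylocta-2,6-diene | CC(C)=CCC/C(C)=C/CBr | starting material
6 | geranyl phenyl sulfone | CC(C)=CCC/C(C)=C/CS(=O)(=O)c1ccccc1 | intermediate
7 | lithiated geranyl phenyl sulfone (α-lithio derivative of 6) | CC(C)=CCC/C(C)=C/[CH-]S(=O)(=O)c1ccccc1.[Li+] | intermediate (not isolated)
8 | tert-butyl{[(2Z,6E,10E)-9-(benzenesulfonyl)-3,7,11,15-tetramethylhexadeca-2,6,10,14-tetraen-1-yl]oxy}dimethylsilane (racemic at C9) | CC(C)(C)[Si](C)(C)OC/C=C(C)\CC/C=C(\C)CC(/C=C(\C)CCC=C(C)C)S(=O)(=O)c1ccccc1 | intermediate
9 | tert-butyldimethyl{[(2Z,6E,10E)-3,7,11,15-tetramethylhexadeca-2,6,10,14-tetraen-1-yl]oxy}silane | CC(C)(C)[Si](C)(C)OC/C=C(C)\CC/C=C(\C)CC/C=C(\C)CCC=C(C)C | intermediate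
10 | (2Z,6E,10E)-3,7,11,15-tetramethylhexadeca-2,6,10,14-tetraen-1-ol | OC/C=C(C)\CC/C=C(\C)CC/C=C(\C)CCC=C(C)C | intermediate
11 | (2Z,6E,10E)-3,7,11,15-tetramethylhexadeca-2,6,10,14-tetraen-1-yl acetate | CC(=O)OC/C=C(C)\CC/C=C(\C)CC/C=C(\C)CCC=C(C)C | intermediate
12 | (2S)-2-[(1S,3aR,8aS)-3a,6-dimethyl-1,2,3,3a,4,7,8,8a-octahydroazulen-1-yl]-6-methylhept-5-en-2-ol | CC(C)=CCC[C@](C)(O)[C@H]1CC[C@]2(C)CC=C(C)CC[C@@H]12 | intermediate
13 | triethylsilyl ether of 12 at C1' | CC(C)=CCC[C@](C)(O[Si](CC)(CC)CC)[C@H]1CC[C@]2(C)CC=C(C)CC[C@@H]12 | intermediate
14 | bis-epoxide of 13: (5S,6R)-5,6-epoxide and (4'S)-4',5'-epoxide | CC1(C)O[C@H]1CC[C@](C)(O[Si](CC)(CC)CC)[C@H]1CC[C@]2(C)C[C@@H]3O[C@]3(C)CC[C@@H]12 | intermediate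
15 | (3S,6S)-6-[(1S,3aR,5S,8aS)-5-hydroxy-3a-methyl-6-methylidenedecahydroazulen-1-yl]-2-methyl-6-[(triethylsilyl)oxy]hept-1-en-3-ol | C=C(C)[C@H](CC[C@](C)(O[Si](CC)(CC)CC)[C@H]1CC[C@]2(C)C[C@H](O)C(=C)CC[C@@H]12)O | intermediate
16 | (3S,6S)-6-[(1S,3aR,5S,8aS)-5-acetoxy-3a-methyl-6-methylidenedecahydroazulen-1-yl]-2-methyl-6-[(triethylsilyl)oxy]hept-1-en-3-yl acetate | C=C(C)[C@H](CC[C@](C)(O[Si](CC)(CC)CC)[C@H]1CC[C@]2(C)C[C@H](OC(C)=O)C(=C)CC[C@@H]12)OC(C)=O | intermediate
17 | (3S,6S)-6-[(1S,3aR,5S,8aS)-5-acetoxy-3a-methyl-6-methylidenedecahydroazulen-1-yl]-6-hydroxy-2-methylhept-1-en-3-yl acetate | C=C(C)[C@H](CC[C@](C)(O)[C@H]1CC[C@]2(C)C[C@H](OC(C)=O)C(=C)CC[C@@H]12)OC(C)=O | target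

## Step count and risks

Total: 14 steps. Longest linear sequence: 13 steps (1 to 17 through steps 1–3 and 5–14); step 4 is a one-step side branch.

**Step 9 (key step, proposed new method).** The most likely failure is regiochemical: the allyl cation is attacked by C8a of the neighbouring alkene in the Markovnikov sense, which closes a six-membered ring and leaves a tertiary cation at C3a. Further failure modes are protonation of the electron-rich terminal alkene by the strong acid, proton loss instead of hydration, and insufficient control of the tether fold or of the absolute sense.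

The fallback uses known chemistry and builds the bicycle ring by ring. None of the open-chain compounds 1–11 can be reused, so it does not branch from a numbered intermediate: it sets out from commercial diallyl adipate F1 and comes back to the route at compound 12.
- Dieckmann cyclisation of diallyl adipate F1 (NaH, toluene) gives allyl 2-oxocyclopentane-1-carboxylate F2. C-Methylation (MeI, K2CO3, acetone) gives allyl 1-methyl-2-oxocyclopentane-1-carboxylate F3.
- Decarboxylative asymmetric allylic alkylation (Pd2(dba)3, (R)-t-BuPHOX, THF; ligand sense by analogy with the six-membered series) is expected to give (2R)-2-methyl-2-(prop-2-en-1-yl)cyclopentan-1-one F4. This fixes C3a, with the allyl group as the future C4–C5 unit.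
- Aldol addition of the only possible enolate to acetaldehyde (LDA, THF, −78 °C) gives hydroxy ketone F5. Mesylation (MsCl, Et3N) gives the mesylate F6 (not isolated), and elimination with DBU gives the (E)-ethylidene ketone F7.
- 1,2-Addition of the organocerium reagent from 3-methylbut-3-enylmagnesium bromide and CeCl3 gives the tertiary allylic alcohol F8. Oxidative 1,3-transposition with pyridinium chlorochromate, (C5H5NH)(CrO3Cl) (Babler–Dauben oxidation), moves the oxygen to the future C1' and gives the acylcyclopentene F9.
- Ring-closing metathesis with the second-generation Grubbs catalyst, RuCl2(=CHPh)(PCy3)(H2IMes), in CH2Cl2 at 40 °C joins the allyl group and the 1,1-disubstituted alkene. This closes the seven-membered ring with its C5=C6 alkene and gives the bicyclic enone F10.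
- Lithium in liquid ammonia reduces only the enone. Protonation at C8a anti to the angular methyl should give the trans fusion, and kinetic protonation of the enolate at C1 from the same, less hindered face should place the acetyl group cis to C8, giving the methyl ketone F11.
- Addition of 4-methylpent-3-enylmagnesium bromide with CeCl3 at −78 °C then gives 12. The Felkin–Anh model with C8a as the large substituent predicts the S configuration at C1'.

The line has ten operations and uses only established reaction types.

**Step 11 (double Shi epoxidation).** Facial selectivity at the ring alkene may be poor, because a 1-methylcycloalkene-type alkene offers the catalyst little steric differentiation and the ring conformation may not reinforce it; over-oxidation is a lesser concern. The fallback sets out from 13 and comes back at 15; it moves stereocontrol from the epoxidation to a ketone reduction. Unselective epoxidation of 13 with mCPBA (NaHCO3, CH2Cl2) gives the bis-epoxide as a diastereomer mixture F12. The isomerisation of step 12 then gives the diol mixture F13, and Dess–Martin periodinane gives the dienedione F14. Corey–Bakshi–Shibata reduction with (R)-2-methyl-CBS-oxazaborolidine and catecholborane, in which each alkenyl group acts as the large substituent, should then deliver both S-configured allylic alcohols of 15.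

**Step 12 (epoxide isomerisation).** The amide may abstract a proton from the ring methylene C7 instead of the methyl group, or the Lewis-acidic aluminium may trigger a hydride shift to a ketone. The fallback sets out from 14 and comes back at 15 and makes no new compound (F0). It changes the mechanism from concerted syn-deprotonation to homolysis: Cp2TiCl (trivalent titanium, from Cp2TiCl2 and Mn, THF) opens each epoxide at the tertiary carbon. The tertiary radical is captured by a second equivalent, and β-hydride elimination from the least hindered position, a methyl group, should give the same methylidene and isopropenyl alcohols with the C–O configurations untouched.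

**Step 6 (desulfonylation).** Equilibration within the π-allyl palladium intermediate could erode the position or E geometry of the C10=C11 alkene, which would falsify the stereochemical code of the key step. The fallback sets out from bromide 4 and comes back at 9, bypassing 6, 7 and 8. Geranyl chloride F15 is converted with activated barium (from BaI2 and lithium biphenylide, THF, −78 °C) into geranylbarium chloride F16. This couples with 4 at its α-carbon by direct substitution, with retention of both alkene geometries, so that no sulfone and no π-allyl species are involved.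

## Further compounds

F1 | step 9 | diallyl adipate, di(prop-2-en-1-yl) hexanedioate | C=CCOC(=O)CCCCC(=O)OCC=C
F2 | step 9 | allyl 2-oxocyclopentane-1-carboxylate (racemic) | C=CCOC(=O)C1CCCC1=O
F3 | step 9 | allyl 1-methyl-2-oxocyclopentane-1-carboxylate (racemic) | C=CCOC(=O)C1(C)CCCC1=O
F4 | step 9 | (2R)-2-methyl-2-(prop-2-en-1-yl)cyclopentan-1-one | O=C1CCC[C@]1(C)CC=C
F5 | step 9 | (2R)-5-(1-hydroxyethyl)-2-methyl-2-(prop-2-en-1-yl)cyclopentan-1-one (mixture at C5 and at the carbinol carbon) | CC(O)C1CC[C@](C)(CC=C)C1=O
F6 | step 9 | methanesulfonate of F5 | CC(OS(C)(=O)=O)C1CC[C@](C)(CC=C)C1=O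
F7 | step 9 | (2R,5E)-5-ethylidene-2-methyl-2-(prop-2-en-1-yl)cyclopentan-1-one | C/C=C1/C(=O)[C@@](C)(CC=C)CC1
F8 | step 9 | (2R,5E)-5-ethylidene-2-methyl-1-(3-methylbut-3-en-1-yl)-2-(prop-2-en-1-yl)cyclopentan-1-ol (both C1 epimers) | C/C=C1/C(O)(CCC(C)=C)[C@@](C)(CC=C)CC1
F9 | step 9 | 1-[(3R)-3-methyl-2-(3-methylbut-3-en-1-yl)-3-(prop-2-en-1-yl)cyclopent-1-en-1-yl]ethan-1-one | CC(=O)C1=C(CCC(C)=C)[C@@](C)(CC=C)CC1
F10 | step 9 | 1-[(3aR)-3a,6-dimethyl-2,3,3a,4,7,8-hexahydroazulen-1-yl]ethan-1-one | CC(=O)C1=C2CCC(C)=CC[C@@]2(C)CC1
F11 | step 9 | 1-[(1S,3aR,8aS)-3a,6-dimethyl-1,2,3,3a,4,7,8,8a-octahydroazulen-1-yl]ethan-1-one | CC(=O)[C@H]1CC[C@]2(C)CC=C(C)CC[C@@H]12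
F12 | step 11 | bis-epoxide of 13 as a mixture of diastereomers at C5, C6 and C4' | CC1(C)OC1CC[C@](C)(O[Si](CC)(CC)CC)[C@H]1CC[C@]2(C)CC3OC3(C)CC[C@@H]12
F13 | step 11 | C5/C4' diastereomer mixture of diol 15 | C=C(C)C(O)CC[C@](C)(O[Si](CC)(CC)CC)[C@H]1CC[C@]2(C)CC(O)C(=C)CC[C@@H]12
F14 | step 11 | dienedione: C5 ketone with C6 methylidene and C4' ketone with isopropenyl, C1' triethylsilyl ether | C=C(C)C(=O)CC[C@](C)(O[Si](CC)(CC)CC)[C@H]1CC[C@]2(C)CC(=O)C(=C)CC[C@@H]12
F0 | step 12 | none | none
F15 | step 6 | geranyl chloride, (2E)-1-chloro-3,7-dimethylocta-2,6-diene | CC(C)=CCC/C(C)=C/CCl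
F16 | step 6 | geranylbarium chloride | CC(C)=CCC/C(C)=C/C[Ba]Cl
A1 | alternative 1 | 3-(1,3-dioxolan-2-ylmethyl)cyclopent-2-en-1-one | O=C1C=C(CC2OCCO2)CC1
A2 | alternative 1 | (2R,3R)-3-(1,3-dioxolan-2-ylmethyl)-3-methyl-2-(prop-2-en-1-yl)cyclopentan-1-one | O=C1CC[C@](C)(CC2OCCO2)[C@H]1CC=C
A3 | alternative 2 | trans-fused six–seven bicyclic α-diazoketone (diazo carbon = future C1, keto carbon = future C1', angular methyl on C3a, ethylene ketal at C5; C3a and C8a as in the target) | O=C1CC[C@]2(C)CC3(OCCO3)CCC[C@H]2C1=[N+]=[N-]
A4 | alternative 2 | methyl (1S,3aR,8aS)-5,5-(ethylenedioxy)-3a-methyldecahydroazulene-1-carboxylate | COC(=O)[C@H]1CC[C@]2(C)CC3(OCCO3)CCC[C@@H]12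
A5 | alternative 3 | (3S,6S)-6-[(1S,2S,3R)-2-(3-bromobut-3-en-1-yl)-3-methyl-3-(2-oxoethyl)cyclopentyl]-6-hydroxy-2-methylhept-1-en-3-yl acetate | C=C(C)[C@H](CC[C@](C)(O)[C@H]1CC[C@](C)(CC=O)[C@H]1CCC(Br)=C)OC(C)=O
A6 | alternative 3 | (3S,6S)-6-hydroxy-6-[(1S,3aR,5S,8aS)-5-hydroxy-3a-methyl-6-methylidenedecahydroazulen-1-yl]-2-methylhept-1-en-3-yl acetate | C=C(C)[C@H](CC[C@](C)(O)[C@H]1CC[C@]2(C)C[C@H](O)C(=C)CC[C@@H]12)OC(C)=O
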